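The flask holds 36 mM of substrate against 54.0 mM of partner, so substrate is the limiting reagent, and we keep the books per mole of it, with 1.50 mol of partner beside each.

| flask | substrate | partner | remark | time |
|---|---|---|---|---|
| violet | 18 mM | 54 mM | run made earlier |  |
| teal | 72 mM | 54 mM | run made earlier |  |
| grey | 36 mM | 81 mM | run made earlier |  |
| flask | 36 mM | 54.0 mM |  | 5.0 h |

- violet (time / h: product / %): 0.833: 92; 1.50: 93; 2.50: 96; 3.00: 96
- teal (time / h: product / %): 0.833: 60; 1.50: 62; 2.50: 59; 3.00: 62
- grey (time / h: product / %): 0.833: 90; 1.50: 87; 2.50: 90; 3.00: 91

(standard deviation of a reading: 1.5 percentage points)

- the reaction counts as stopped when no species that holds the substrate changes by six tenths of a point or more over the second half of the time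

- which holds at 5.0 h: what has brought the reaction to rest, or that it has not come to rest (all of the substrate has reacted / forward and back rates have come level / it is still moving / the partner has run out first)
- how much product there is at 5.0 h, in percent of the substrate charged

Our ledger reads as follows. A share x of the substrate becomes product, takes x of partner and, as we assume, frees x of a released group. The rest, one minus x, stays booked as substrate, and partner keeps 1.50 minus x.

Teal shows how such books close. It reads 60% at 0.833 h, 59% at 2.50 h and 62% at 3.00 h, so we read no drift against a scatter of 1.5 percentage points on each reading. Its mean of 60.8% stops short of the 75.0% its partner allows, so we take forward and back rates to have come level. Its books give 6.60 for [product][released group]/([substrate][partner]), the whole unconverted share counted as substrate: the closing ratio. Grey, read the same way, gives 5.63, lower, but from an unconverted share of 10.5% against teal's 39.2%.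

Setting the flask's ledger to teal's ratio, we get 83.9% product at rest by 5.0 h.

The forecast, made from the same runs, notes that the “readings are flat from 0.83 h on” and says forward and back rates have come level, with 84% product.

The flask gives 84.3%, and forward and back rates have come level: product stands at 84.3% at 2.50 h and at 84.3% at 50.0 h.

    substrate + partner ⇌ product + released group (K = 8.94, k = 0.202 L mol⁻¹ s⁻¹)
    substrate ⇌ dormant form (K = 0.300, k = 0.00132 s⁻¹)

Booked our way, with the whole unconverted share counted as substrate, the flask's own product gives a closing ratio of 6.88; that unconverted share in fact stands in two forms at 5.00 h, 12.1% substrate and 3.63% dormant form.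

With 61 mM of substrate, 0.885 equiv of partner, the closing ratio gives 67.4% product. The computed flask gives 67.8%.

All runs stem from a simulated flask with made-up constants, noise included.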